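**Strategy.** Ring A holds four contiguous functionalised carbons: oxygenated C3, methyl-bearing C4, the quaternary methyl carbon C5 and the ring-fusion carbon C10. The route cuts this array back to (R)-4-(silyloxymethyl)-3-methylcyclohex-2-enone, whose side chain is the future C9. In one operation a vinylcopper reagent attacks C5 on the face away from the C9 arm and the resulting enolate is methylated at C4; this joins three components, fixes C5 and C4 relative to C10 and leaves C3 as a ketone. The vinyl group supplies C6. Ring B (C5–C10) is closed later by alkoxyallylation of the C9 aldehyde and olefin metathesis, then oxidised at C8, isopropenylated at C7 and reduced.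

Key step: step 6

Assumption: in the lipase acetylation of step 4 the (R)-alcohol is taken to be the slower-reacting enantiomer; if the preference is the reverse, the (R)-enantiomer is taken from the acetate fraction by lipase-mediated methanolysis and nothing else changes.

Convention: C1–C15 are the eremophilane locants of the target (ring A = C1–C5 and C10, ring B = C5–C10); α and β are the faces of the decalin drawn with the C5 methyl group β.

Step 1
Reactants: 1 ethyl 2-methyl-4-oxocyclohex-2-ene-1-carboxylate (Hagemann's ester, racemic)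
Product: 2 ethyl 7-methyl-1,4-dioxaspiro[4.5]dec-7-ene-8-carboxylate
Conditions: HOCH2CH2OH, p-TsOH (cat.), toluene, reflux, Dean–Stark
Reagents that add atoms: ethylene glycol, OCCO
Why: Acid-catalysed ketalisation of a β-methylcyclohexenone goes with the usual shift of the double bond to the β,γ-position, here conjugated with the ester; the product has no stereocentre, and any unshifted isomer converges on the same enone in step 3.

Step 2
Reactants: 2 ethyl 7-methyl-1,4-dioxaspiro[4.5]dec-7-ene-8-carboxylate
Product: 3 (7-methyl-1,4-dioxaspiro[4.5]dec-7-en-8-yl)methanol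
Conditions: LiAlH4, THF, 0 °C
Reagents that add atoms: none
Why: LiAlH4 reduction of the conjugated ester gives the primary allylic alcohol and leaves the ketal and the tetrasubstituted alkene untouched.

Step 3
Reactants: 3 (7-methyl-1,4-dioxaspiro[4.5]dec-7-en-8-yl)methanol
Product: 5 rac-4-(hydroxymethyl)-3-methylcyclohex-2-en-1-one, via deconjugated ketone 4 (not isolated)
Conditions: 1 M HCl (aq), THF, 23 °C
Reagents that add atoms: water, O
Why: Aqueous acid hydrolyses the dioxolane to 4 and then moves the double bond into conjugation through the dienol (enone isomerisation), the protonation at ring C4 (the future C10) creating the stereocentre as a racemate.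

Step 4
Reactants: 5 rac-4-(hydroxymethyl)-3-methylcyclohex-2-en-1-one
Product: 6 (4R)-4-(hydroxymethyl)-3-methylcyclohex-2-en-1-one
Conditions: Burkholderia cepacia lipase (Amano PS), vinyl acetate, t-BuOMe, 23 °C, stopped beyond half conversion; chromatography
Reagents that add atoms: none
Why: Lipase-catalysed enantioselective acetylation (enzymatic kinetic resolution) of a primary alcohol with a β-stereocentre, carried past half conversion, should leave the slower-reacting (R)-alcohol in high enantiomeric purity, separable from the (S)-acetate.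

Step 5
Reactants: 6 (4R)-4-(hydroxymethyl)-3-methylcyclohex-2-en-1-one
Product: 7 (4R)-4-{[tert-butyl(dimethyl)silyl]oxymethyl}-3-methylcyclohex-2-en-1-one
Conditions: TBSCl, imidazole, DMF, 0 → 23 °C
Reagents that add atoms: tert-butyldimethylsilyl chloride, CC(C)(C)[Si](C)(C)Cl
Why: Silylation of a primary alcohol with imidazole does not enolise the γ-position, so the C10 configuration is retained.

Step 6
Reactants: 7 (4R)-4-{[tert-butyl(dimethyl)silyl]oxymethyl}-3-methylcyclohex-2-en-1-one; 8 vinylmagnesium bromide; 9 iodomethane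
Product: 13 (2R,3S,4R)-4-{[tert-butyl(dimethyl)silyl]oxymethyl}-3-ethenyl-2,3-dimethylcyclohexan-1-one, via trimethylsilyl enol ether 10 (not isolated), via lithium enolate 11 (not isolated), via C4-epimeric ketone 12 (not isolated)
Conditions: 8, CuBr·SMe2 (cat.), Me3SiCl, HMPA, THF, –78 °C; volatiles evaporated; MeLi, THF, 0 °C; 9, HMPA, –78 → 0 °C; NH4Cl (aq); crude product: NaOMe, MeOH, 23 °C
Reagents that add atoms: vinylmagnesium bromide, C=C[Mg]Br; iodomethane, CI
Why: Transmetalation gives a vinyl organocopper species of monovalent copper that adds 1,4 to the enone with Me3SiCl trapping to give enol silane 10, MeLi cleaves the Si–O bond to the regiodefined lithium enolate 11, and 11 is C-methylated at C4 by SN2 attack on MeI. The closest known reaction type is the tandem cuprate conjugate addition–enolate alkylation of 4-substituted and β,β-disubstituted cyclohexenones by way of the enol silane. No ring is closed. C5 is controlled by C10: allylic 1,2-strain against the C5 methyl holds the CH2OTBS arm pseudoaxial and the vinyl group enters axially on the opposite face, so the vinyl carbon C6 and the C9 arm end trans. C4 is set under thermodynamic control: whatever epimer mixture the alkylation gives (attack anti to the pseudoaxial C5 methyl would favour 12), methoxide equilibrates it through the C3 enolate to the equatorial methyl of 13, cis to the C5 methyl. The step needs alkylation at C4 in preference to C2, which the regiospecific enolate from 10, excess MeI and HMPA at low temperature secure by keeping alkylation ahead of proton transfer.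

Step 7
Reactants: 13 (2R,3S,4R)-4-{[tert-butyl(dimethyl)silyl]oxymethyl}-3-ethenyl-2,3-dimethylcyclohexan-1-one
Product: 14 (1R,2R,3S,4R)-4-{[tert-butyl(dimethyl)silyl]oxymethyl}-3-ethenyl-2,3-dimethylcyclohexan-1-ol
Conditions: Li, NH3 (l), THF, EtOH, –78 °C; NH4Cl
Reagents that add atoms: none
Why: Dissolving-metal reduction of a hindered cyclohexanone gives the thermodynamically preferred equatorial C3 alcohol (trans to the C4 methyl), whereas axial hydride delivery would be blocked by the axial C5 methyl; the isolated vinyl group and the silyl ether are inert.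

Step 8
Reactants: 14 (1R,2R,3S,4R)-4-{[tert-butyl(dimethyl)silyl]oxymethyl}-3-ethenyl-2,3-dimethylcyclohexan-1-ol; 15 3-methylbut-2-enoyl chloride
Product: 16 (1R,2R,3S,4R)-4-{[tert-butyl(dimethyl)silyl]oxymethyl}-3-ethenyl-2,3-dimethylcyclohexyl 3-methylbut-2-enoate
Conditions: 15, pyridine, DMAP (cat.), CH2Cl2, 0 → 23 °C
Reagents that add atoms: 3-methylbut-2-enoyl chloride, CC(C)=CC(=O)Cl
Why: DMAP-catalysed acylation of the equatorial secondary alcohol installs the C3 ester early, and pyridine as the base avoids vinylketene formation and deconjugation of the acyl unit.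

Step 9
Reactants: 16 (1R,2R,3S,4R)-4-{[tert-butyl(dimethyl)silyl]oxymethyl}-3-ethenyl-2,3-dimethylcyclohexyl 3-methylbut-2-enoate
Product: 17 (1R,2R,3S,4R)-3-ethenyl-4-(hydroxymethyl)-2,3-dimethylcyclohexyl 3-methylbut-2-enoate
Conditions: HF·pyridine, pyridine, THF, 0 → 23 °C
Reagents that add atoms: none
Why: Buffered fluoride cleavage of the primary silyl ether leaves the ester and the alkene intact.

Step 10
Reactants: 17 (1R,2R,3S,4R)-3-ethenyl-4-(hydroxymethyl)-2,3-dimethylcyclohexyl 3-methylbut-2-enoate
Product: 18 (1R,2R,3R,4R)-3-ethenyl-4-formyl-2,3-dimethylcyclohexyl 3-methylbut-2-enoate (the C9 aldehyde)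
Conditions: Dess–Martin periodinane, NaHCO3, CH2Cl2, 0 → 23 °C
Reagents that add atoms: none
Why: Buffered Dess–Martin oxidation gives the aldehyde without epimerisation at C10, whose equatorial formyl group is in any case the more stable arrangement.

Step 11
Reactants: 18 (1R,2R,3R,4R)-3-ethenyl-4-formyl-2,3-dimethylcyclohexyl 3-methylbut-2-enoate; 19 allyl methoxymethyl ether
Product: 22 3-ethenyl-4-[(1S,2S)-1-hydroxy-2-(methoxymethoxy)but-3-en-1-yl]-2,3-dimethylcyclohexyl 3-methylbut-2-enoate (ring configuration as in 18; C8 S and C9 S in target numbering), via alkoxyallylborane 20 (not isolated), via borinate ester 21 (not isolated)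
Conditions: 19, sec-BuLi, THF, –78 °C; (+)-Ipc2BOMe [from (–)-α-pinene]; BF3·OEt2; 18, –78 °C; then H2O2, pH 7 buffer, MeOH, 0 → 23 °C
Reagents that add atoms: allyl methoxymethyl ether, C=CCOCOC
Why: In this Brown alkoxyallylboration the (Z)-γ-alkoxyallylborane 20 adds through a closed chair transition state, the isopinocampheyl groups from (–)-α-pinene directing C–C bond formation to the Re face of the aldehyde (also the Felkin–Anh face, so the case is matched) to set C9, while the (Z)-enol ether geometry gives the syn C8–C9 relationship and the ester does not react with the neutral borane at –78 °C.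

Step 12
Reactants: 22 syn-homoallylic alcohol of step 11; 23 (E)-2-methylbut-2-enoyl chloride (tigloyl chloride)
Product: 24 3-ethenyl-4-[(1S,2S)-2-(methoxymethoxy)-1-{[(E)-2-methylbut-2-enoyl]oxy}but-3-en-1-yl]-2,3-dimethylcyclohexyl 3-methylbut-2-enoate (ring configuration as in 18)
Conditions: 23, pyridine, DMAP, CH2Cl2, 23 → 40 °C
Reagents that add atoms: (E)-2-methylbut-2-enoyl chloride, C/C=C(\C)C(=O)Cl
Why: DMAP-catalysed acylation of the C9 carbinol introduces the second ester with its stable (E)-geometry and touches no stereocentre.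

Step 13
Reactants: 24 the C3, C9 diester diene of step 12
Product: 25 3α-(3-methylbut-2-enoyloxy)-9α-[(E)-2-methylbut-2-enoyloxy]-8β-(methoxymethoxy)-11,12,13-trinoreremophil-6-ene (trans-decalin, 4β,5β-dimethyl, 10α-H)
Conditions: second-generation Grubbs catalyst RuCl2(=CHPh)(H2IMes)(PCy3) (5 mol %), CH2Cl2, 40 °C
Reagents that add atoms: none
Why: Ring-closing olefin metathesis between the C5 vinyl group and the terminal alkene forms ring B as a cyclohexene (C6=C7) with loss of ethylene, so the vinyl group contributes only C6 while C7 and C8 stem from the allyl unit; the trisubstituted, electron-poor ester alkenes do not take part.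

Step 14
Reactants: 25 the 8β-methoxymethyl ether of step 13
Product: 26 8β-hydroxy-3α-(3-methylbut-2-enoyloxy)-9α-[(E)-2-methylbut-2-enoyloxy]-11,12,13-trinoreremophil-6-ene
Conditions: ZnBr2, n-PrSH, CH2Cl2, 0 °C
Reagents that add atoms: none
Why: Lewis-acid-mediated thiolysis (transacetalisation) removes the methoxymethyl group within minutes under conditions too mild for ester cleavage or acyl migration from O9 to O8.

Step 15
Reactants: 26 the 8β-allylic alcohol of step 14
Product: 27 3α-(3-methylbut-2-enoyloxy)-9α-[(E)-2-methylbut-2-enoyloxy]-11,12,13-trinoreremophil-6-en-8-one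
Conditions: Dess–Martin periodinane, NaHCO3, CH2Cl2, 0 → 23 °C
Reagents that add atoms: none
Why: Dess–Martin oxidation of the allylic C8 alcohol gives the 6-en-8-one directly, so no allylic C–H oxidation is needed, and C9 is untouched under the buffered conditions.

Step 16
Reactants: 27 the 6-en-8-one of step 15
Product: 28 7-iodo-3α-(3-methylbut-2-enoyloxy)-9α-[(E)-2-methylbut-2-enoyloxy]-11,12,13-trinoreremophil-6-en-8-one
Conditions: I2, pyridine, CH2Cl2, 23 °C
Reagents that add atoms: iodine, II
Why: In this Johnson α-iodination of an enone, pyridine adds reversibly to C6, the enolate is iodinated at C7 and pyridine is eliminated, while the β-substituted unsaturated esters are too unreactive to enter the sequence.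

Step 17
Reactants: 28 the 7-iodo enone of step 16; 29 isopropenylboronic acid pinacol ester
Product: 30 3α-(3-methylbut-2-enoyloxy)-9α-[(E)-2-methylbut-2-enoyloxy]eremophila-6,11-dien-8-one
Conditions: 29, PdCl2(dppf)·CH2Cl2 (5 mol %), Ph3As, Cs2CO3, DMF–THF–H2O, 23 °C
Reagents that add atoms: isopropenylboronic acid pinacol ester, C=C(C)B1OC(C)(C)C(C)(C)O1
Why: In this Suzuki–Miyaura coupling zerovalent palladium inserts into the C7–I bond, the isopropenyl group is transferred from boron and reductive elimination forms the C7–C11 bond, the mild base at ambient temperature sparing the α-acyloxy ketone.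

Step 18
Reactants: 30 the 6,11-dien-8-one of step 17
Product: 33 3α-(3-methylbut-2-enoyloxy)-9α-[(E)-2-methylbut-2-enoyloxy]eremophil-11-en-8-one (4β,5β-dimethyl, 7α-isopropenyl, 10α-H; CNP0164025.1), via copper enolate 31 (not isolated), via C7 epimer 32 (not isolated)
Conditions: [(Ph3P)CuH]6, H2O, toluene, 23 °C; then Et3N, CH2Cl2, 23 °C
Reagents that add atoms: none
Why: In this conjugate reduction with Stryker's reagent hydride is delivered to C6 of the enone in preference to the more substituted, less electrophilic enoates, water protonates copper enolate 31 at C7 (α-protonation keeps the C11–C12 double bond out of conjugation), and the amine equilibrates any axial epimer 32 through the enol to the equatorial isopropenyl group of 33, which avoids the 1,3-diaxial contact with the C5 methyl.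

**Compound list**

1 | ethyl 2-methyl-4-oxocyclohex-2-ene-1-carboxylate (Hagemann's ester, racemic) | CCOC(=O)C1CCC(=O)C=C1C | starting material
2 | ethyl 7-methyl-1,4-dioxaspiro[4.5]dec-7-ene-8-carboxylate | CCOC(=O)C1=C(C)CC2(CC1)OCCO2 | intermediate
3 | (7-methyl-1,4-dioxaspiro[4.5]dec-7-en-8-yl)methanol | OCC1=C(C)CC2(CC1)OCCO2 | intermediate
4 | 4-(hydroxymethyl)-3-methylcyclohex-3-en-1-one (deconjugated ketone, not isolated) | OCC1=C(C)CC(=O)CC1 | intermediate
5 | rac-4-(hydroxymethyl)-3-methylcyclohex-2-en-1-one | CC1=CC(=O)CCC1CO | intermediate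
6 | (4R)-4-(hydroxymethyl)-3-methylcyclohex-2-en-1-one | CC1=CC(=O)CC[C@H]1CO | intermediate
7 | (4R)-4-{[tert-butyl(dimethyl)silyl]oxymethyl}-3-methylcyclohex-2-en-1-one | CC1=CC(=O)CC[C@H]1CO[Si](C)(C)C(C)(C)C | intermediate
8 | vinylmagnesium bromide | C=C[Mg]Br | starting material
9 | iodomethane | CI | starting material
10 | tert-butyl{[(1R,2S)-2-ethenyl-2-methyl-4-(trimethylsilyloxy)cyclohex-3-en-1-yl]methoxy}dimethylsilane (trimethylsilyl enol ether, not isolated) | C=C[C@]1(C)C=C(O[Si](C)(C)C)CC[C@H]1CO[Si](C)(C)C(C)(C)C | intermediate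
11 | lithium enolate corresponding to 10 (not isolated) | C=C[C@]1(C)C=C([O-])CC[C@H]1CO[Si](C)(C)C(C)(C)C.[Li+] | intermediate
12 | (2S,3S,4R)-4-{[tert-butyl(dimethyl)silyl]oxymethyl}-3-ethenyl-2,3-dimethylcyclohexan-1-one (C4 epimer of 13, not isolated) | C=C[C@]1(C)[C@H](C)C(=O)CC[C@H]1CO[Si](C)(C)C(C)(C)C | intermediate
13 | (2R,3S,4R)-4-{[tert-butyl(dimethyl)silyl]oxymethyl}-3-ethenyl-2,3-dimethylcyclohexan-1-one | C=C[C@]1(C)[C@@H](C)C(=O)CC[C@H]1CO[Si](C)(C)C(C)(C)C | intermediate
14 | (1R,2R,3S,4R)-4-{[tert-butyl(dimethyl)silyl]oxymethyl}-3-ethenyl-2,3-dimethylcyclohexan-1-ol | C=C[C@]1(C)[C@@H](C)[C@H](O)CC[C@H]1CO[Si](C)(C)C(C)(C)C | intermediate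
15 | 3-methylbut-2-enoyl chloride | CC(C)=CC(=O)Cl | starting material
16 | (1R,2R,3S,4R)-4-{[tert-butyl(dimethyl)silyl]oxymethyl}-3-ethenyl-2,3-dimethylcyclohexyl 3-methylbut-2-enoate | C=C[C@]1(C)[C@@H](C)[C@H](OC(=O)C=C(C)C)CC[C@H]1CO[Si](C)(C)C(C)(C)C | intermediate
17 | (1R,2R,3S,4R)-3-ethenyl-4-(hydroxymethyl)-2,3-dimethylcyclohexyl 3-methylbut-2-enoate | C=C[C@]1(C)[C@@H](C)[C@H](OC(=O)C=C(C)C)CC[C@H]1CO | intermediate
18 | (1R,2R,3R,4R)-3-ethenyl-4-formyl-2,3-dimethylcyclohexyl 3-methylbut-2-enoate | C=C[C@]1(C)[C@@H](C)[C@H](OC(=O)C=C(C)C)CC[C@H]1C=O | intermediate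
19 | allyl methoxymethyl ether, 3-(methoxymethoxy)prop-1-ene | C=CCOCOC | starting material
20 | [(Z)-3-(methoxymethoxy)prop-2-en-1-yl]bis[(1S,2R,3S,5S)-isopinocampheyl]borane (not isolated) | COCO/C=C\CB([C@H]1C[C@H]2C[C@@H]([C@@H]1C)C2(C)C)[C@H]1C[C@H]2C[C@@H]([C@@H]1C)C2(C)C | intermediate
21 | diisopinocampheylborinate ester of 22 at O9 (not isolated) | C=C[C@]1(C)[C@@H](C)[C@H](OC(=O)C=C(C)C)CC[C@H]1[C@H](OB([C@H]2C[C@H]3C[C@@H]([C@@H]2C)C3(C)C)[C@H]2C[C@H]3C[C@@H]([C@@H]2C)C3(C)C)[C@@H](OCOC)C=C | intermediate
22 | 3-ethenyl-4-[(1S,2S)-1-hydroxy-2-(methoxymethoxy)but-3-en-1-yl]-2,3-dimethylcyclohexyl 3-methylbut-2-enoate (ring configuration as in 18) | C=C[C@]1(C)[C@@H](C)[C@H](OC(=O)C=C(C)C)CC[C@H]1[C@H](O)[C@@H](OCOC)C=C | intermediate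
23 | (E)-2-methylbut-2-enoyl chloride (tigloyl chloride) | C/C=C(\C)C(=O)Cl | starting material
24 | 3-ethenyl-4-[(1S,2S)-2-(methoxymethoxy)-1-{[(E)-2-methylbut-2-enoyl]oxy}but-3-en-1-yl]-2,3-dimethylcyclohexyl 3-methylbut-2-enoate (ring configuration as in 18) | C=C[C@]1(C)[C@@H](C)[C@H](OC(=O)C=C(C)C)CC[C@H]1[C@H](OC(=O)/C(C)=C/C)[C@@H](OCOC)C=C | intermediate
25 | 3α-(3-methylbut-2-enoyloxy)-9α-[(E)-2-methylbut-2-enoyloxy]-8β-(methoxymethoxy)-11,12,13-trinoreremophil-6-ene | C1=C[C@]2(C)[C@@H](C)[C@H](OC(=O)C=C(C)C)CC[C@H]2[C@H](OC(=O)/C(C)=C/C)[C@H]1OCOC | intermediate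
26 | 8β-hydroxy-3α-(3-methylbut-2-enoyloxy)-9α-[(E)-2-methylbut-2-enoyloxy]-11,12,13-trinoreremophil-6-ene | C1=C[C@]2(C)[C@@H](C)[C@H](OC(=O)C=C(C)C)CC[C@H]2[C@H](OC(=O)/C(C)=C/C)[C@H]1O | intermediate
27 | 3α-(3-methylbut-2-enoyloxy)-9α-[(E)-2-methylbut-2-enoyloxy]-11,12,13-trinoreremophil-6-en-8-one | O=C1C=C[C@]2(C)[C@@H](C)[C@H](OC(=O)C=C(C)C)CC[C@H]2[C@@H]1OC(=O)/C(C)=C/C | intermediate
28 | 7-iodo-3α-(3-methylbut-2-enoyloxy)-9α-[(E)-2-methylbut-2-enoyloxy]-11,12,13-trinoreremophil-6-en-8-one | O=C1C(I)=C[C@]2(C)[C@@H](C)[C@H](OC(=O)C=C(C)C)CC[C@H]2[C@@H]1OC(=O)/C(C)=C/C | intermediate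
29 | isopropenylboronic acid pinacol ester | C=C(C)B1OC(C)(C)C(C)(C)O1 | starting material
30 | 3α-(3-methylbut-2-enoyloxy)-9α-[(E)-2-methylbut-2-enoyloxy]eremophila-6,11-dien-8-one | C=C(C)C1=C[C@]2(C)[C@@H](C)[C@H](OC(=O)C=C(C)C)CC[C@H]2[C@H](OC(=O)/C(C)=C/C)C1=O | intermediate
31 | copper enolate (C7=C8–O–Cu, monovalent copper, phosphine-ligated) formed from 30 (not isolated) | C=C(C)C=1C[C@]2(C)[C@@H](C)[C@H](OC(=O)C=C(C)C)CC[C@H]2[C@H](OC(=O)/C(C)=C/C)C=1O[Cu] | intermediate
32 | C7 epimer of 33 (7β-isopropenyl, not isolated) | C=C(C)[C@H]1C[C@]2(C)[C@@H](C)[C@H](OC(=O)C=C(C)C)CC[C@H]2[C@H](OC(=O)/C(C)=C/C)C1=O | intermediate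
33 | 3α-(3-methylbut-2-enoyloxy)-9α-[(E)-2-methylbut-2-enoyloxy]eremophil-11-en-8-one (CNP0164025.1) | C=C(C)[C@@H]1C[C@]2(C)[C@@H](C)[C@H](OC(=O)C=C(C)C)CC[C@H]2[C@H](OC(=O)/C(C)=C/C)C1=O | target

**Step count and risk**

Total step count: 18. Longest linear sequence: 18 steps (1 → 33).

Steps most likely to fail:

1. Step 6. What may go wrong: proton transfer between the hindered lithium enolate and the ketone already formed, which moves the enolate toward C2 and leads to over-methylation and unmethylated ketone; the C4 equilibration may also stop short. Fallback, setting out from 7 and returning at 13: the conjugate addition is run alone (8, CuBr·SMe2, Me3SiCl, Et3N quench) and enol silane 10 is isolated. Treatment with dimethyl(methylidene)ammonium iodide in CH2Cl2 should give the Mannich base 4-{[tert-butyl(dimethyl)silyl]oxymethyl}-2-[(dimethylamino)methyl]-3-ethenyl-3-methylcyclohexan-1-one F1, a C–C bond formation that needs no free enolate and so cannot scramble the regiochemistry. Quaternisation with MeI and elimination with NaHCO3 should give the 2-methylidene ketone F2. Conjugate reduction of this exocyclic enone with [(Ph3P)CuH]6, followed by the same methoxide equilibration, should deliver 13.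

2. Step 18. What may go wrong: protonation of the enolate on the less hindered α face of C7, giving the axial epimer; migration of the C11–C12 double bond into conjugation with the ketone during the base equilibration; acyl shift at the α-acyloxy ketone while the enolate is present. Fallback, setting out from 27 and returning at 33: conjugate hydrosilylation of 27 (Et3SiH, catalytic [(Ph3P)CuH]6, toluene) should give the triethylsilyl enol ether 3α-(3-methylbut-2-enoyloxy)-9α-[(E)-2-methylbut-2-enoyloxy]-8-(triethylsilyloxy)-11,12,13-trinoreremophil-7-ene F3. Palladium-catalysed α-alkenylation of F3 with 2-bromopropene through the tin enolate (Bu3SnF, PdCl2[P(o-tolyl)3]2, toluene, 80 °C) would then form the C7–C11 bond on the open α face, anti to the C5 methyl. The isopropenyl group is thereby placed equatorial directly under non-basic conditions, and neither a protonation at C7 nor a base equilibration is needed.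

3. Step 4. What may go wrong: weak enantiodiscrimination by the lipase for a primary alcohol whose stereocentre lies one carbon away, so that high enantiomeric purity is reached only at high conversion and with heavy loss of material. Fallback, setting out from 3 and returning at 7: silylation of 3 (TBSCl, imidazole) should give tert-butyl(dimethyl)[(7-methyl-1,4-dioxaspiro[4.5]dec-7-en-8-yl)methoxy]silane F4. Neutral deketalisation (catalytic I2, acetone) should give the deconjugated ketone 4-{[tert-butyl(dimethyl)silyl]oxymethyl}-3-methylcyclohex-3-en-1-one F5. Enantioselective isomerisation of this β,γ-unsaturated ketone to the conjugated enone would follow, using a cinchona-derived primary amine (9-amino-9-deoxy-epi-quinine or its quinidine-derived pseudoenantiomer, whichever gives the (R) product) and a carboxylic acid co-catalyst. C10 is then set by face-selective γ-protonation of the dienamine, and no material is discarded.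

**Further compounds**

F1 | step 6 | (3S,4R)-4-{[tert-butyl(dimethyl)silyl]oxymethyl}-2-[(dimethylamino)methyl]-3-ethenyl-3-methylcyclohexan-1-one (mixture at C2) | C=C[C@]1(C)C(CN(C)C)C(=O)CC[C@H]1CO[Si](C)(C)C(C)(C)C
F2 | step 6 | (3S,4R)-4-{[tert-butyl(dimethyl)silyl]oxymethyl}-3-ethenyl-3-methyl-2-methylidenecyclohexan-1-one | C=C[C@]1(C)C(=C)C(=O)CC[C@H]1CO[Si](C)(C)C(C)(C)C
F3 | step 18 | 3α-(3-methylbut-2-enoyloxy)-9α-[(E)-2-methylbut-2-enoyloxy]-8-(triethylsilyloxy)-11,12,13-trinoreremophil-7-ene | CC[Si](CC)(CC)OC1=CC[C@]2(C)[C@@H](C)[C@H](OC(=O)C=C(C)C)CC[C@H]2[C@@H]1OC(=O)/C(C)=C/C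
F4 | step 4 | tert-butyl(dimethyl)[(7-methyl-1,4-dioxaspiro[4.5]dec-7-en-8-yl)methoxy]silane | CC(C)(C)[Si](C)(C)OCC1=C(C)CC2(CC1)OCCO2
F5 | step 4 | 4-{[tert-butyl(dimethyl)silyl]oxymethyl}-3-methylcyclohex-3-en-1-one | CC(C)(C)[Si](C)(C)OCC1=C(C)CC(=O)CC1
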